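(Readings and results are simulated with constants of no real substance, and the scatter is random.)

In a closed flask of constant volume every unit of free monomer charged stays in the flask, so I followed one unit and asked where it sits late in the run.

| flask | free monomer | initiator | temperature | remark | time |
|---|---|---|---|---|---|
| larch | 1.7 M | 0.5 mol% | 110 °C | the very flask that is asked about, followed so far |  |
| cedar | 2.5 M | 0.5 mol% | 105 °C | run made earlier |  |
| flask | 1.7 M | 0.5 mol% | 110 °C |  | 5.0 h |

| run | time / h | monomer in chains / % |
|---|---|---|
| larch | 0.833 | 35.0 |
| larch | 1.50 | 32.7 |
| larch | 2.50 | 29.7 |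
| larch | 3.00 | 28.6 |
| larch | 4.00 | 24.1 |
| cedar | 0.417 | 27.7 |
| cedar | 1.33 | 40.3 |
| cedar | 2.50 | 30.6 |
| cedar | 4.00 | 23.8 |
| cedar | 5.00 | 22.5 |

(readings scatter by 1 percentage point)

- monomer in chains, in percent of the free monomer first charged, at 5.0 h
- which option adds most monomer in chains ("none" when 2 percentage points or less is all one gets) (Sunday's / Friday's / Saturday's / none)
- monomer in chains present, with what was taken out counted in, in percent of the free monomer first charged, after Friday's
- monomer in chains present, with what was taken out counted in, in percent of the free monomer first charged, after Saturday's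

- Sunday's: at 5.0 h raise the temperature by 25 K, then wait 2.5 h
- Friday's: change nothing and wait 2.5 h more
- Saturday's: at 5.0 h take out 90% of the monomer in chains then present, then wait 2.5 h

- monomer in chains taken out counts as made
- the analysis behind the earlier runs scatters by 1 percentage point, standard deviation

Cedar rose and then fell, and larch fell from its first reading on, so units were leaving chains for a form I could not read. The bench rule says that a late reading of a levelling curve is its end value. At 4.00 h larch read 24.1% and cedar 23.8%, a gap of 0.3 percentage points, smaller than the scatter of 1 point, although charge and temperature differed. I therefore called their mean the late share, the chance that a reacted unit sits in chains once the early overshoot is past: 24.0%. I read the peak as kinetic control and the late share as thermodynamic control.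

The rule stops where a reading is not yet the share:

cedar at 1.33 h: reading over late share = 1.68

larch at 3.00 h: reading over late share = 1.19

Cedar's readings took 2.67 h to come down, and the further wait is 0.936 of that, so I counted on a full return after a withdrawal, at some risk. I also took the whole charge as reacted by 5.0 h, which no reading shows.

now and Friday's: 24.0%, with no gain

Saturday's, taken out: 21.6%

Saturday's, left in the flask: 78.4%

Saturday's, back in chains: 18.8%

Saturday's, total: 40.3%

Two runs with a gap inside the scatter gave me no sign for Sunday's, so I named Saturday's.

The forecast, lower than my total, gave 22% now, 20% after Friday's and 31% after Saturday's, named Saturday's, and held of Sunday's that “heating probably favours depolymerisation, so it gains nothing”.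

The flask gave 25.9% now, 25.7% after Friday's and 42.9% after Saturday's; Sunday's was best, adding 27 points against 17 points for Saturday's.

    free monomer + growing radical → monomer in chains + growing radical, rate k1*[growing radical]*[free monomer] (k = 5.20 × 10⁵ L mol⁻¹ min⁻¹, Ea = 28.0 kJ mol⁻¹)
    free monomer + initiating radical → growing radical + monomer in chains (k = 1.60 × 10⁵ L mol⁻¹ s⁻¹, Ea = 18.0 kJ mol⁻¹)
    initiator → 2 initiating radical (k = 0.00190 min⁻¹, Ea = 111 kJ mol⁻¹)
    monomer in chains ⇌ isomer of the product (K = 2.90, k = 0.0250 min⁻¹, Ea = 116 kJ mol⁻¹, ΔH = −61.0 kJ mol⁻¹)
    2 growing radical → dead chain (k = 2.00 × 10⁸ L mol⁻¹ s⁻¹, Ea = 15.0 kJ mol⁻¹)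
    (constants at 110 °C)

At 5.0 h the flask held 0.61% free monomer, so the late share predicted 23.9% in chains against the 25.9% found. The neighbouring flask was the same flask read at 80 min, when it held 22.9% free monomer and 43.0% isomer of the product. The same reckoning gave 18.5% in chains for that neighbour, but it held 34.1%, which is 1.84 times the reckoned amount.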